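**Plan**

- Numbering: C1 is the stereocentre and C2–C3 the ethylene chain; ring A is the 4-methoxyphenyl on C1, ring B the 2,6-dimethoxy-4-styrylphenyl on C1, ring C the 4-hydroxy-2-methoxyphenyl on C3, ring D the stilbene phenol.
- Enabling feature: ring A is bonded to the rest only through C1 and carries nothing but a methoxy group para to C1, so it can be grown last on C1 from a 2-pyrone whose C5 holds C1.
- Cuts: the ring B–vinyl bond (Heck); two bonds of ring A, the ortho–meta bond on one side and the meta–para bond on the other, counted from the ring carbon held by C1 (pyrone plus 1,1-dimethoxyethene, with a removable methyl ester on the remaining meta carbon activating the diene); the pyrone ring; the C1–C2 bond (conjugate addition).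
- Forward order: the ring C arylethyl bromide and the ring B cinnamic thioester are joined at C1–C2, the thioester end becomes the pyrone, ring A closes, the ester is removed, ring D is attached by Heck coupling, and both phenols are freed.
- Stereochemistry: C1 (S) is set once, in step 7, by copper-catalysed asymmetric Grignard addition while C1 carries a single aryl group; no later step touches it.

Key step: step 11

Assumption: (R)-Tol-BINAP is written in step 7 by analogy with additions to simple S-ethyl cinnamothioates; if this substrate responded in the opposite sense, the (S) ligand would be used with no other change.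

**Route**

Step 1
Reactants: 1 4-hydroxy-2-methoxybenzaldehyde
Product: 2 2-methoxy-4-(methoxymethoxy)benzaldehyde
Conditions: MeOCH2Cl, i-Pr2NEt, CH2Cl2, 0 °C to rt
Reagents that add atoms: chloromethyl methyl ether, COCCl
Why: O-alkylation of the phenoxide gives the methoxymethyl ether, which tolerates the organometallic, hydride and basic steps ahead and is removed in the last step.

Step 2
Reactants: 2 2-methoxy-4-(methoxymethoxy)benzaldehyde
Product: 3 1-ethenyl-2-methoxy-4-(methoxymethoxy)benzene
Conditions: Ph3PCH3Br, KOt-Bu, THF, 0 °C to rt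
Reagents that add atoms: methyltriphenylphosphonium bromide, C[P+](c1ccccc1)(c1ccccc1)c1ccccc1.[Br-]
Why: Wittig methylenation of an aromatic aldehyde with the unstabilised ylide is reliable and leaves the acetal-type ether untouched.

Step 3
Reactants: 3 1-ethenyl-2-methoxy-4-(methoxymethoxy)benzene
Product: 5 2-[2-methoxy-4-(methoxymethoxy)phenyl]ethanol, via alkylborane 4 (not isolated)
Conditions: 9-BBN, THF, 0 °C to rt; then NaOH, H2O2, 0 °C to rt
Reagents that add atoms: hydrogen peroxide, OO
Why: Anti-Markovnikov hydroboration with the bulky borane places boron on the terminal carbon (4), and alkaline peroxide oxidation replaces it by OH without harming the base-stable ether.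

Step 4
Reactants: 5 2-[2-methoxy-4-(methoxymethoxy)phenyl]ethanol
Product: 6 1-(2-bromoethyl)-2-methoxy-4-(methoxymethoxy)benzene
Conditions: CBr4, PPh3, CH2Cl2, 0 °C
Reagents that add atoms: carbon tetrabromide, BrC(Br)(Br)Br
Why: Appel bromination converts the primary alcohol into the bromide under near-neutral conditions that spare the acid-labile ether.

Step 5
Reactants: 7 4-bromo-2,6-dimethoxybenzaldehyde
Product: 9 (2E)-3-(4-bromo-2,6-dimethoxyphenyl)prop-2-enoic acid, via arylidenemalonic acid 8 (not isolated)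
Conditions: CH2(CO2H)2, pyridine, piperidine (cat.), 95 °C
Reagents that add atoms: malonic acid, OC(=O)CC(=O)O
Why: Knoevenagel condensation in the Doebner modification, in which 8 decarboxylates in hot pyridine to the thermodynamically favoured E-cinnamic acid.

Step 6
Reactants: 9 (2E)-3-(4-bromo-2,6-dimethoxyphenyl)prop-2-enoic acid
Product: 10 S-ethyl (2E)-3-(4-bromo-2,6-dimethoxyphenyl)prop-2-enethioate
Conditions: EtSH, DCC, DMAP (cat.), CH2Cl2, 0 °C to rt
Reagents that add atoms: ethanethiol, CCS
Why: Steglich-type carbodiimide coupling gives the thioester, the acceptor class reactive enough for copper-catalysed Grignard conjugate addition.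

Step 7
Reactants: 10 S-ethyl (2E)-3-(4-bromo-2,6-dimethoxyphenyl)prop-2-enethioate; 6 1-(2-bromoethyl)-2-methoxy-4-(methoxymethoxy)benzene
Product: 12 S-ethyl (3S)-3-(4-bromo-2,6-dimethoxyphenyl)-5-[2-methoxy-4-(methoxymethoxy)phenyl]pentanethioate, via arylethylmagnesium bromide 11 (not isolated)
Conditions: 6, Mg, Et2O, rt; then CuI (3 mol %), (R)-Tol-BINAP (3.3 mol %), 10, t-BuOMe, −70 °C, slow addition of 11; aq. NH4Cl
Reagents that add atoms: none
Why: Copper-catalysed asymmetric conjugate addition of a Grignard reagent to an α,β-unsaturated thioester, in which the bisphosphine-bound monovalent copper alkyl derived from 11 should add to the Si face of the β-carbon and so set C1 as (S) while it carries only one aryl group; low temperature and slow addition should suppress 1,2-addition and leave the aryl bromide alone.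

Step 8
Reactants: 12 S-ethyl (3S)-3-(4-bromo-2,6-dimethoxyphenyl)-5-[2-methoxy-4-(methoxymethoxy)phenyl]pentanethioate
Product: 13 (3S)-3-(4-bromo-2,6-dimethoxyphenyl)-5-[2-methoxy-4-(methoxymethoxy)phenyl]pentanal
Conditions: i-Bu2AlH, CH2Cl2, −78 °C; aq. potassium sodium tartrate
Reagents that add atoms: none
Why: DIBAL-H reduces thioesters to aldehydes at −78 °C without over-reduction, and C1, being β to the carbonyl, cannot epimerise.

Step 9
Reactants: 13 (3S)-3-(4-bromo-2,6-dimethoxyphenyl)-5-[2-methoxy-4-(methoxymethoxy)phenyl]pentanal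
Product: 14 dimethyl 2-[(3S)-3-(4-bromo-2,6-dimethoxyphenyl)-5-[2-methoxy-4-(methoxymethoxy)phenyl]pentylidene]propanedioate
Conditions: CH2(CO2Me)2, piperidine (cat.), AcOH (cat.), toluene, 4 Å MS, 60 °C
Reagents that add atoms: dimethyl malonate, COC(=O)CC(=O)OC
Why: Knoevenagel condensation of an aliphatic aldehyde with dimethyl malonate gives the alkylidenemalonate, which turns the CH2 next to C1 into an acidic vinylogous malonate position.

Step 10
Reactants: 14 dimethyl 2-[(3S)-3-(4-bromo-2,6-dimethoxyphenyl)-5-[2-methoxy-4-(methoxymethoxy)phenyl]pentylidene]propanedioate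
Product: 16 methyl 5-[(1S)-1-(4-bromo-2,6-dimethoxyphenyl)-3-[2-methoxy-4-(methoxymethoxy)phenyl]propyl]-2-oxo-2H-pyran-3-carboxylate, via aminodiene 15 (not isolated)
Conditions: t-BuOCH(NMe2)2, toluene, 80 °C; then AcOH–THF–H2O (3:1:1), 45 °C
Reagents that add atoms: tert-butoxybis(dimethylamino)methane, CN(C)C(OC(C)(C)C)N(C)C; water, O
Why: Vinylogous aminomethylenation of the γ-CH2 gives the push-pull aminodiene 15, and hydrolysis of its enamine in weak aqueous acid followed by lactonisation onto the cis ester is the known 2-pyrone synthesis from 5-aminopenta-2,4-dienoates; the acid is mild enough for the methoxymethyl ether, and the C1–H is not acidified by the cross-conjugated system.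

Step 11
Reactants: 16 methyl 5-[(1S)-1-(4-bromo-2,6-dimethoxyphenyl)-3-[2-methoxy-4-(methoxymethoxy)phenyl]propyl]-2-oxo-2H-pyran-3-carboxylate; 17 1,1-dimethoxyethene
Product: 20 methyl 5-[(1S)-1-(4-bromo-2,6-dimethoxyphenyl)-3-[2-methoxy-4-(methoxymethoxy)phenyl]propyl]-2-methoxybenzoate, via bridged lactone 18 (not isolated), via dimethoxycyclohexadiene 19 (not isolated)
Conditions: 17 (5 equiv), toluene, 110 °C, sealed tube
Reagents that add atoms: none
Why: The electron-poor diene of 16 (pyrone C3 to C6, lowered further by the C3 ester) and the electron-rich alkene 17 should combine in an inverse-electron-demand (4+2) cycloaddition to the bridged lactone 18, which expels CO2 by cycloreversion to the cyclohexadiene 19, and 19 aromatises by 1,2-elimination of methanol. The closest known reaction type is the aryl annulation of 3-methoxycarbonyl-2-pyrones with ketene acetals to give 2-methoxybenzoates, which tolerates alkyl groups at C5 and C6. Ring A closes as a six-membered carbocycle by intermolecular cycloaddition, the two new ring bonds being pyrone C6 to the CH2 carbon of 17 and pyrone C3 to the acetal carbon of 17. No new stereocentre survives, because the bridgehead centres of 18 are lost on aromatisation, and C1 is untouched under neutral thermal conditions. The selectivity needed is regiochemical: the nucleophilic CH2 terminus of 17 must bond to C6, the position conjugated to both the lactone and the ester carbonyl, so that the surviving methoxy group ends para to C1 and ortho to the ester; the matched polarisation of both partners secures this.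

Step 12
Reactants: 20 methyl 5-[(1S)-1-(4-bromo-2,6-dimethoxyphenyl)-3-[2-methoxy-4-(methoxymethoxy)phenyl]propyl]-2-methoxybenzoate
Product: 21 5-[(1S)-1-(4-bromo-2,6-dimethoxyphenyl)-3-[2-methoxy-4-(methoxymethoxy)phenyl]propyl]-2-methoxybenzoic acid
Conditions: LiOH, THF–MeOH–H2O, 45 °C; then 1 M HCl to pH 3, 0 °C
Reagents that add atoms: lithium hydroxide, [Li+].[OH-]
Why: Saponification of the methyl benzoate gives the acid, while the methoxymethyl ether, aryl bromide and aryl methyl ethers are inert to base.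

Step 13
Reactants: 21 5-[(1S)-1-(4-bromo-2,6-dimethoxyphenyl)-3-[2-methoxy-4-(methoxymethoxy)phenyl]propyl]-2-methoxybenzoic acid
Product: 22 5-bromo-2-[(1S)-3-[2-methoxy-4-(methoxymethoxy)phenyl]-1-(4-methoxyphenyl)propyl]-1,3-dimethoxybenzene
Conditions: Ag2CO3 (10 mol %), AcOH (5 mol %), DMSO, 120 °C
Reagents that add atoms: none
Why: Silver-catalysed protodecarboxylation, well established for ortho-alkoxybenzoic acids and tolerant of aryl bromides, removes the activating carboxyl group and leaves ring A as the para-substituted anisole.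

Step 14
Reactants: 22 5-bromo-2-[(1S)-3-[2-methoxy-4-(methoxymethoxy)phenyl]-1-(4-methoxyphenyl)propyl]-1,3-dimethoxybenzene; 23 4-ethenylphenyl acetate
Product: 24 4-[(E)-2-[3,5-dimethoxy-4-[(1S)-3-[2-methoxy-4-(methoxymethoxy)phenyl]-1-(4-methoxyphenyl)propyl]phenyl]ethenyl]phenyl acetate
Conditions: Pd(OAc)2 (5 mol %), P(o-tol)3 (10 mol %), Et3N, DMF, 100 °C
Reagents that add atoms: none
Why: Heck reaction, in which zerovalent palladium formed from Pd(OAc)2 inserts into the aryl bromide and syn-carbopalladation at the terminal styrene carbon followed by syn β-hydride elimination gives the E-stilbene.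

Step 15
Reactants: 24 4-[(E)-2-[3,5-dimethoxy-4-[(1S)-3-[2-methoxy-4-(methoxymethoxy)phenyl]-1-(4-methoxyphenyl)propyl]phenyl]ethenyl]phenyl acetate
Product: 25 4-[(3S)-3-[4-[(E)-2-(4-hydroxyphenyl)ethenyl]-2,6-dimethoxyphenyl]-3-(4-methoxyphenyl)propyl]-3-methoxyphenol
Conditions: HCl (3 M aq.), MeOH, 45 °C
Reagents that add atoms: none
Why: Acid-catalysed methanolysis cleaves the methoxymethyl acetal and transesterifies the aryl acetate in one operation, leaving the four aryl methyl ethers, the stilbene and C1 untouched.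

**Compound list**

1 | 4-hydroxy-2-methoxybenzaldehyde | COc1cc(O)ccc1C=O | starting material
2 | 2-methoxy-4-(methoxymethoxy)benzaldehyde | COCOc1ccc(C=O)c(OC)c1 | intermediate
3 | 1-ethenyl-2-methoxy-4-(methoxymethoxy)benzene | C=Cc1ccc(OCOC)cc1OC | intermediate
4 | 9-[2-[2-methoxy-4-(methoxymethoxy)phenyl]ethyl]-9-borabicyclo[3.3.1]nonane | COCOc1ccc(CCB2C3CCCC2CCC3)c(OC)c1 | intermediate
5 | 2-[2-methoxy-4-(methoxymethoxy)phenyl]ethanol | COCOc1ccc(CCO)c(OC)c1 | intermediate
6 | 1-(2-bromoethyl)-2-methoxy-4-(methoxymethoxy)benzene | COCOc1ccc(CCBr)c(OC)c1 | intermediate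
7 | 4-bromo-2,6-dimethoxybenzaldehyde | COc1cc(Br)cc(OC)c1C=O | starting material
8 | 2-[(4-bromo-2,6-dimethoxyphenyl)methylidene]propanedioic acid | COc1cc(Br)cc(OC)c1C=C(C(=O)O)C(=O)O | intermediate
9 | (2E)-3-(4-bromo-2,6-dimethoxyphenyl)prop-2-enoic acid | COc1cc(Br)cc(OC)c1/C=C/C(=O)O | intermediate
10 | S-ethyl (2E)-3-(4-bromo-2,6-dimethoxyphenyl)prop-2-enethioate | CCSC(=O)/C=C/c1c(OC)cc(Br)cc1OC | intermediate
11 | bromo[2-[2-methoxy-4-(methoxymethoxy)phenyl]ethyl]magnesium | COCOc1ccc(CC[Mg]Br)c(OC)c1 | intermediate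
12 | S-ethyl (3S)-3-(4-bromo-2,6-dimethoxyphenyl)-5-[2-methoxy-4-(methoxymethoxy)phenyl]pentanethioate | CCSC(=O)C[C@H](CCc1ccc(OCOC)cc1OC)c1c(OC)cc(Br)cc1OC | intermediate
13 | (3S)-3-(4-bromo-2,6-dimethoxyphenyl)-5-[2-methoxy-4-(methoxymethoxy)phenyl]pentanal | O=CC[C@H](CCc1ccc(OCOC)cc1OC)c1c(OC)cc(Br)cc1OC | intermediate
14 | dimethyl 2-[(3S)-3-(4-bromo-2,6-dimethoxyphenyl)-5-[2-methoxy-4-(methoxymethoxy)phenyl]pentylidene]propanedioate | COC(=O)C(=CC[C@H](CCc1ccc(OCOC)cc1OC)c1c(OC)cc(Br)cc1OC)C(=O)OC | intermediate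
15 | dimethyl 2-[(3S)-3-(4-bromo-2,6-dimethoxyphenyl)-2-[(dimethylamino)methylidene]-5-[2-methoxy-4-(methoxymethoxy)phenyl]pentylidene]propanedioate (enamine geometry not defined) | COC(=O)C(=CC(=CN(C)C)[C@H](CCc1ccc(OCOC)cc1OC)c1c(OC)cc(Br)cc1OC)C(=O)OC | intermediate
16 | methyl 5-[(1S)-1-(4-bromo-2,6-dimethoxyphenyl)-3-[2-methoxy-4-(methoxymethoxy)phenyl]propyl]-2-oxo-2H-pyran-3-carboxylate | COC(=O)c1cc([C@H](CCc2ccc(OCOC)cc2OC)c2c(OC)cc(Br)cc2OC)coc1=O | intermediate
17 | 1,1-dimethoxyethene | C=C(OC)OC | starting material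
18 | methyl 6-[(1S)-1-(4-bromo-2,6-dimethoxyphenyl)-3-[2-methoxy-4-(methoxymethoxy)phenyl]propyl]-8,8-dimethoxy-3-oxo-2-oxabicyclo[2.2.2]oct-5-ene-4-carboxylate (bridgehead configuration not defined) | COC(=O)C12C=C([C@H](CCc3ccc(OCOC)cc3OC)c3c(OC)cc(Br)cc3OC)C(CC1(OC)OC)OC2=O | intermediate
19 | methyl 3-[(1S)-1-(4-bromo-2,6-dimethoxyphenyl)-3-[2-methoxy-4-(methoxymethoxy)phenyl]propyl]-6,6-dimethoxycyclohexa-1,3-diene-1-carboxylate | COC(=O)C1=CC([C@H](CCc2ccc(OCOC)cc2OC)c2c(OC)cc(Br)cc2OC)=CCC1(OC)OC | intermediate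
20 | methyl 5-[(1S)-1-(4-bromo-2,6-dimethoxyphenyl)-3-[2-methoxy-4-(methoxymethoxy)phenyl]propyl]-2-methoxybenzoate | COC(=O)c1cc([C@H](CCc2ccc(OCOC)cc2OC)c2c(OC)cc(Br)cc2OC)ccc1OC | intermediate
21 | 5-[(1S)-1-(4-bromo-2,6-dimethoxyphenyl)-3-[2-methoxy-4-(methoxymethoxy)phenyl]propyl]-2-methoxybenzoic acid | OC(=O)c1cc([C@H](CCc2ccc(OCOC)cc2OC)c2c(OC)cc(Br)cc2OC)ccc1OC | intermediate
22 | 5-bromo-2-[(1S)-3-[2-methoxy-4-(methoxymethoxy)phenyl]-1-(4-methoxyphenyl)propyl]-1,3-dimethoxybenzene | COc1ccc([C@H](CCc2ccc(OCOC)cc2OC)c2c(OC)cc(Br)cc2OC)cc1 | intermediate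
23 | 4-ethenylphenyl acetate (4-acetoxystyrene) | CC(=O)Oc1ccc(C=C)cc1 | starting material
24 | 4-[(E)-2-[3,5-dimethoxy-4-[(1S)-3-[2-methoxy-4-(methoxymethoxy)phenyl]-1-(4-methoxyphenyl)propyl]phenyl]ethenyl]phenyl acetate | COc1ccc([C@H](CCc2ccc(OCOC)cc2OC)c2c(OC)cc(/C=C/c3ccc(OC(C)=O)cc3)cc2OC)cc1 | intermediate
25 | 4-[(3S)-3-[4-[(E)-2-(4-hydroxyphenyl)ethenyl]-2,6-dimethoxyphenyl]-3-(4-methoxyphenyl)propyl]-3-methoxyphenol | COc1ccc([C@H](CCc2ccc(O)cc2OC)c2c(OC)cc(/C=C/c3ccc(O)cc3)cc2OC)cc1 | target

**Step count**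

Total: 15 steps. Longest linear sequence: 13 steps (steps 1–4 and 7–15).

**Steps most likely to fail**

1. Step 7. The β-carbon carries a di-ortho-substituted, electron-rich aryl group, so conjugate addition may be slow, and background 1,2-addition or poor facial discrimination may erode yield and enantiopurity. The fallback sets out from 9 and comes back at 12. The acid 9 would be activated with t-BuCOCl and Et3N (THF, −20 °C) as its pivaloyl mixed anhydride F1. Treatment of this with (S)-4-phenyl-1,3-oxazolidin-2-one and LiCl should give the N-enoyl oxazolidinone F2. Addition of the Grignard reagent 11 with CuBr·SMe2 in THF at −40 °C should occur on the chelated s-cis imide at the face away from the phenyl group and give the (3S) adduct F3, purifiable as a single diastereomer. LiSEt (from EtSH and n-BuLi, THF, 0 °C) would then exchange the auxiliary for the ethyl thioester 12.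

2. Step 10. Aminomethylenation at the methylene flanked by C1 may stay incomplete, and the acid stage may cause partial loss of the methoxymethyl group before ring closure is finished. The fallback sets out from 13 and comes back at 16, reversing the order in which the pyrone carbons are attached. Aldehyde 13 would be condensed with pyrrolidine (4 Å MS, toluene, rt) to the enamine F4. Its nucleophilic carbon would add to dimethyl 2-(methoxymethylidene)propanedioate with loss of methanol (toluene, 50 °C) to give the pyrrolidinyl diene F5. Brief treatment with aqueous acetic acid should then hydrolyse the enamine and close the lactone to 16.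

3. Step 11. Cycloaddition next to the bulky C5 substituent may be sluggish, with oligomerisation of the ketene acetal or incomplete aromatisation competing. The fallback sets out from 13 and comes back at 22, building ring A by annulation and dehydrogenation. Amine-catalysed Michael addition of 13 to methyl vinyl ketone (pyrrolidine cat., CH2Cl2, rt) would give the keto aldehyde F6. Intramolecular aldol condensation (KOH, MeOH, rt; Robinson annulation) would give the 4-substituted cyclohexenone F7. Aerobic dehydrogenation (Pd(O2CCF3)2, 2-(dimethylamino)pyridine, TsOH, O2, DMSO, 80 °C) would give the phenol F8, and O-methylation (MeI, K2CO3, acetone) would give 22.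

**Further compounds**

F1 | step 7 | (2E)-3-(4-bromo-2,6-dimethoxyphenyl)prop-2-enoic 2,2-dimethylpropanoic anhydride | COc1cc(Br)cc(OC)c1/C=C/C(=O)OC(=O)C(C)(C)C
F2 | step 7 | (4S)-3-[(2E)-3-(4-bromo-2,6-dimethoxyphenyl)prop-2-enoyl]-4-phenyl-1,3-oxazolidin-2-one | COc1cc(Br)cc(OC)c1/C=C/C(=O)N1C(=O)OC[C@@H]1c1ccccc1
F3 | step 7 | (4S)-3-[(3S)-3-(4-bromo-2,6-dimethoxyphenyl)-5-[2-methoxy-4-(methoxymethoxy)phenyl]pentanoyl]-4-phenyl-1,3-oxazolidin-2-one | O=C(C[C@H](CCc1ccc(OCOC)cc1OC)c1c(OC)cc(Br)cc1OC)N1C(=O)OC[C@@H]1c1ccccc1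
F4 | step 10 | 1-[(1E,3S)-3-(4-bromo-2,6-dimethoxyphenyl)-5-[2-methoxy-4-(methoxymethoxy)phenyl]pent-1-en-1-yl]pyrrolidine | C1CCN(C1)/C=C/[C@H](CCc1ccc(OCOC)cc1OC)c1c(OC)cc(Br)cc1OC
F5 | step 10 | dimethyl 2-[(3S)-3-(4-bromo-2,6-dimethoxyphenyl)-5-[2-methoxy-4-(methoxymethoxy)phenyl]-2-(pyrrolidin-1-ylmethylidene)pentylidene]propanedioate | COC(=O)C(=CC(=CN1CCCC1)[C@H](CCc1ccc(OCOC)cc1OC)c1c(OC)cc(Br)cc1OC)C(=O)OC
F6 | step 11 | 2-[(1S)-1-(4-bromo-2,6-dimethoxyphenyl)-3-[2-methoxy-4-(methoxymethoxy)phenyl]propyl]-5-oxohexanal (C2 not defined) | CC(=O)CCC(C=O)[C@H](CCc1ccc(OCOC)cc1OC)c1c(OC)cc(Br)cc1OC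
F7 | step 11 | 4-[(1S)-1-(4-bromo-2,6-dimethoxyphenyl)-3-[2-methoxy-4-(methoxymethoxy)phenyl]propyl]cyclohex-2-en-1-one (ring C4 not defined) | O=C1C=CC(CC1)[C@H](CCc1ccc(OCOC)cc1OC)c1c(OC)cc(Br)cc1OC
F8 | step 11 | 4-[(1S)-1-(4-bromo-2,6-dimethoxyphenyl)-3-[2-methoxy-4-(methoxymethoxy)phenyl]propyl]phenol | Oc1ccc([C@H](CCc2ccc(OCOC)cc2OC)c2c(OC)cc(Br)cc2OC)cc1
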